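**Plan**
- Retrosynthetic cuts, in order: the C8–CH2 bond of the prenyl group (traced back to an O5-prenyl ether); the C6–C(=O) and C(=O)–CH2 bonds together (to a C6 iodide, carbon monoxide and a benzylic zinc reagent); the C6–I bond (to C6–H); and last the pyran ring bonds C4–C4a and O1–C2 (to 5-methoxyresorcinol and 3-methylbut-2-enal).
- Enabling feature: the ketone carbon is a single carbon at the CO oxidation level lying between C6 of the chromene benzo ring (the carbon between oxygen-bearing C5 and C7) and the benzylic CH2 of the 4-hydroxyphenyl ring. This maps onto aryl iodide + CO + benzylzinc.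
- Forward order: the pyran ring is the only ring made and is closed first. Then come MOM protection, ortho-lithiation/iodination at C6, the three-component ketone assembly, MOM removal, O-prenylation at O5, Claisen–Cope transfer of prenyl to C8 and desilylation.
- Stereochemistry: the target has no stereocentre and no stereogenic double bond, so nothing has to be set; the stereocentres of the transient dienones disappear on rearomatisation.

Key step: step 7

Remark: because the molecule is achiral, "single enantiomer" is taken to mean the compound exactly as drawn.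

**Route**

Step 1
Reactants: 1 5-methoxyresorcinol; 2 3-methylbut-2-enal
Product: 3 7-methoxy-2,2-dimethyl-2H-chromen-5-ol
Conditions: EDDA (10 mol%), toluene, 110 °C, 1 in excess, 2 added slowly
Reagents that add atoms: none
Why: Amine-catalysed Knoevenagel-type condensation at the ring carbon between the two hydroxyls gives an o-quinone methide that closes by oxa-6π electrocyclisation (formal [3+3] chromene annulation of a resorcinol with an enal); 5-substituted resorcinols annulate preferentially at this carbon, the excess of 1 suppresses a second annulation, and any 7-hydroxy-5-methoxy isomer is removed by chromatography.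

Step 2
Reactants: 3 7-methoxy-2,2-dimethyl-2H-chromen-5-ol
Product: 4 7-methoxy-5-(methoxymethoxy)-2,2-dimethyl-2H-chromene
Conditions: MOMCl, i-Pr2NEt, CH2Cl2, 0 °C to rt
Reagents that add atoms: chloromethyl methyl ether, COCCl
Why: O-Alkylation of the only phenol with MOMCl and Hünig's base (Williamson-type acetal formation) installs a group that masks the hydroxyl and directs the coming metalation.

Step 3
Reactants: 4 7-methoxy-5-(methoxymethoxy)-2,2-dimethyl-2H-chromene
Product: 6 6-iodo-7-methoxy-5-(methoxymethoxy)-2,2-dimethyl-2H-chromene, via 6-lithiochromene 5 (not isolated)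
Conditions: n-BuLi, THF, 0 °C; then I2, THF, −78 °C to rt
Reagents that add atoms: iodine, II; n-butyllithium, CCCC[Li] (lithium of 5 only)
Why: Directed ortho-metalation removes the C6 hydrogen, which lies between the chelating OMOM group and the methoxy group, in preference to C8–H, which is flanked only by OMe and the hindered ring ether oxygen, and iodine traps the aryllithium.

Step 4
Reactants: 7 4-hydroxybenzyl alcohol
Product: 8 [4-(triisopropylsilyloxy)phenyl]methanol
Conditions: TIPSCl (1.0 equiv), imidazole, DMF, 0 °C
Reagents that add atoms: triisopropylsilyl chloride, CC(C)[Si](Cl)(C(C)C)C(C)C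
Why: Imidazole-mediated silylation should take the more acidic phenolic hydroxyl ahead of the benzylic alcohol when one equivalent of the bulky chlorosilane is used (chemoselective silyl ether formation).

Step 5
Reactants: 8 [4-(triisopropylsilyloxy)phenyl]methanol
Product: 9 [4-(chloromethyl)phenoxy]triisopropylsilane
Conditions: SOCl2, pyridine, CH2Cl2, 0 °C
Reagents that add atoms: thionyl chloride, O=S(Cl)Cl
Why: Chlorodehydroxylation of the benzylic alcohol through its chlorosulfite, with pyridine scavenging HCl so that the aryl silyl ether survives.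

Step 6
Reactants: 9 [4-(chloromethyl)phenoxy]triisopropylsilane
Product: 10 [4-(triisopropylsilyloxy)benzyl]zinc chloride (LiCl complex, titrated THF solution)
Conditions: Zn dust (activated with BrCH2CH2Br, TMSCl), LiCl, THF, 25 °C
Reagents that add atoms: zinc, [Zn]
Why: LiCl-promoted direct insertion of zinc into the benzylic C–Cl bond gives the benzylic zinc chloride with little Wurtz coupling, and the aryl silyl ether is inert to it.

Step 7
Reactants: 6 6-iodo-7-methoxy-5-(methoxymethoxy)-2,2-dimethyl-2H-chromene; 10 [4-(triisopropylsilyloxy)benzyl]zinc chloride; 11 carbon monoxide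
Product: 12 1-[7-methoxy-5-(methoxymethoxy)-2,2-dimethyl-2H-chromen-6-yl]-2-[4-(triisopropylsilyloxy)phenyl]ethanone
Conditions: Pd-PEPPSI-IPr (5 mol%), CO (5 bar), THF/NMP, 50 °C, 10 added by syringe pump
Reagents that add atoms: none
Why: Pd(0) inserts into the C6–I bond, CO migrates into the aryl–Pd bond to give the aroyl–palladium species, the benzylic zinc chloride transmetalates, and reductive elimination forms the carbonyl–CH2 bond, so C6–C(=O) and C(=O)–CH2 arise in one operation. The closest known reaction type is the carbonylative Negishi coupling of aryl iodides with benzylic zinc halides to deoxybenzoins, together with NHC–palladium carbonylative couplings of di-ortho-substituted aryl iodides. No ring is closed and no stereocentre is created. The selectivity required is carbonylative over direct aryl–benzyl coupling: the OMOM and OMe groups flanking C6 retard transmetalation at the crowded aryl–palladium stage and favour CO insertion, which relieves that crowding, while CO pressure and slow addition of 10 keep the zinc reagent scarce until the acyl complex has formed. The neutral medium leaves the MOM acetal, the aryl silyl ether and the acid-sensitive chromene olefin untouched.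

Step 8
Reactants: 12 1-[7-methoxy-5-(methoxymethoxy)-2,2-dimethyl-2H-chromen-6-yl]-2-[4-(triisopropylsilyloxy)phenyl]ethanone
Product: 13 1-(5-hydroxy-7-methoxy-2,2-dimethyl-2H-chromen-6-yl)-2-[4-(triisopropylsilyloxy)phenyl]ethanone
Conditions: conc. HCl (cat.), MeOH, 40 °C
Reagents that add atoms: none
Why: Acid-catalysed acetal exchange with methanol removes the MOM group, the freed phenol being hydrogen-bonded to the neighbouring ketone, while the aryl triisopropylsilyl ether and the chromene should survive the dilute acid.

Step 9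
Reactants: 13 1-(5-hydroxy-7-methoxy-2,2-dimethyl-2H-chromen-6-yl)-2-[4-(triisopropylsilyloxy)phenyl]ethanone; 14 prenyl bromide (1-bromo-3-methylbut-2-ene)
Product: 15 1-[7-methoxy-2,2-dimethyl-5-(3-methylbut-2-enyloxy)-2H-chromen-6-yl]-2-[4-(triisopropylsilyloxy)phenyl]ethanone
Conditions: K2CO3, acetone, reflux
Reagents that add atoms: none
Why: Williamson O-alkylation (SN2) of the phenoxide, the only site deprotonated by carbonate, with the allylic bromide; the other phenol stays silylated.

Step 10
Reactants: 15 1-[7-methoxy-2,2-dimethyl-5-(3-methylbut-2-enyloxy)-2H-chromen-6-yl]-2-[4-(triisopropylsilyloxy)phenyl]ethanone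
Product: 18 1-[5-hydroxy-7-methoxy-2,2-dimethyl-8-(3-methylbut-2-enyl)-2H-chromen-6-yl]-2-[4-(triisopropylsilyloxy)phenyl]ethanone, via C6 ortho-dienone 16 (not isolated), via C8 para-dienone 17 (not isolated)
Conditions: PhNEt2, 190 °C, argon
Reagents that add atoms: none
Why: Aromatic Claisen rearrangement to a substituted ortho carbon followed by a Cope shift (para-Claisen, Claisen–Cope sequence) is forced to C8 because both ortho positions C4a and C6 are blocked, the two allyl inversions deliver the normal prenyl group, and tautomerisation of the C8 dienone restores the hydrogen-bonded C5 phenol and erases the transient stereocentres.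

Step 11
Reactants: 18 1-[5-hydroxy-7-methoxy-2,2-dimethyl-8-(3-methylbut-2-enyl)-2H-chromen-6-yl]-2-[4-(triisopropylsilyloxy)phenyl]ethanone
Product: 19 1-[5-hydroxy-7-methoxy-2,2-dimethyl-8-(3-methylbut-2-enyl)-2H-chromen-6-yl]-2-(4-hydroxyphenyl)ethanone (CNP0287261.0)
Conditions: TBAF, AcOH, THF, 0 °C
Reagents that add atoms: none
Why: Fluoride-induced cleavage of the aryl Si–O bond (Si–F bond formation), buffered with acetic acid so that the phenoxides and the enolisable ketone are not exposed to base.

**Compound list**
1 | 5-methoxyresorcinol | COc1cc(O)cc(O)c1 | starting material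
2 | 3-methylbut-2-enal | CC(C)=CC=O | starting material
3 | 7-methoxy-2,2-dimethyl-2H-chromen-5-ol | COc1cc(O)c2C=CC(C)(C)Oc2c1 | intermediate
4 | 7-methoxy-5-(methoxymethoxy)-2,2-dimethyl-2H-chromene | COc1cc2OC(C)(C)C=Cc2c(OCOC)c1 | intermediate
5 | [7-methoxy-5-(methoxymethoxy)-2,2-dimethyl-2H-chromen-6-yl]lithium | COc1cc2OC(C)(C)C=Cc2c(OCOC)c1[Li] | intermediate (not isolated)
6 | 6-iodo-7-methoxy-5-(methoxymethoxy)-2,2-dimethyl-2H-chromene | COc1cc2OC(C)(C)C=Cc2c(OCOC)c1I | intermediate
7 | 4-hydroxybenzyl alcohol | OCc1ccc(O)cc1 | starting material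
8 | [4-(triisopropylsilyloxy)phenyl]methanol | OCc1ccc(O[Si](C(C)C)(C(C)C)C(C)C)cc1 | intermediate
9 | [4-(chloromethyl)phenoxy]triisopropylsilane | ClCc1ccc(O[Si](C(C)C)(C(C)C)C(C)C)cc1 | intermediate
10 | [4-(triisopropylsilyloxy)benzyl]zinc chloride | CC(C)[Si](Oc1ccc(C[Zn]Cl)cc1)(C(C)C)C(C)C | intermediate
11 | carbon monoxide | [C-]#[O+] | starting material
12 | 1-[7-methoxy-5-(methoxymethoxy)-2,2-dimethyl-2H-chromen-6-yl]-2-[4-(triisopropylsilyloxy)phenyl]ethanone | COc1cc2OC(C)(C)C=Cc2c(OCOC)c1C(=O)Cc1ccc(O[Si](C(C)C)(C(C)C)C(C)C)cc1 | intermediate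
13 | 1-(5-hydroxy-7-methoxy-2,2-dimethyl-2H-chromen-6-yl)-2-[4-(triisopropylsilyloxy)phenyl]ethanone | COc1cc2OC(C)(C)C=Cc2c(O)c1C(=O)Cc1ccc(O[Si](C(C)C)(C(C)C)C(C)C)cc1 | intermediate
14 | prenyl bromide (1-bromo-3-methylbut-2-ene) | CC(C)=CCBr | starting material
15 | 1-[7-methoxy-2,2-dimethyl-5-(3-methylbut-2-enyloxy)-2H-chromen-6-yl]-2-[4-(triisopropylsilyloxy)phenyl]ethanone | COc1cc2OC(C)(C)C=Cc2c(OCC=C(C)C)c1C(=O)Cc1ccc(O[Si](C(C)C)(C(C)C)C(C)C)cc1 | intermediate
16 | 7-methoxy-2,2-dimethyl-6-(2-methylbut-3-en-2-yl)-6-{[4-(triisopropylsilyloxy)phenyl]acetyl}-2H-chromen-5(6H)-one (racemic) | COC1=CC2=C(C=CC(C)(C)O2)C(=O)C1(C(C)(C)C=C)C(=O)Cc1ccc(O[Si](C(C)C)(C(C)C)C(C)C)cc1 | intermediate (not isolated)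
17 | 7-methoxy-2,2-dimethyl-8-(3-methylbut-2-enyl)-6-{[4-(triisopropylsilyloxy)phenyl]acetyl}-2H-chromen-5(8H)-one (racemic) | COC1=C(C(=O)Cc2ccc(O[Si](C(C)C)(C(C)C)C(C)C)cc2)C(=O)C2=C(OC(C)(C)C=C2)C1CC=C(C)C | intermediate (not isolated)
18 | 1-[5-hydroxy-7-methoxy-2,2-dimethyl-8-(3-methylbut-2-enyl)-2H-chromen-6-yl]-2-[4-(triisopropylsilyloxy)phenyl]ethanone | COc1c(CC=C(C)C)c2OC(C)(C)C=Cc2c(O)c1C(=O)Cc1ccc(O[Si](C(C)C)(C(C)C)C(C)C)cc1 | intermediate
19 | 1-[5-hydroxy-7-methoxy-2,2-dimethyl-8-(3-methylbut-2-enyl)-2H-chromen-6-yl]-2-(4-hydroxyphenyl)ethanone | COc1c(CC=C(C)C)c2c(c(O)c1C(=O)Cc1ccc(O)cc1)C=CC(C)(C)O2 | target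

**Step count**
Total: 11 steps. Longest linear sequence: 8 steps (1, 2, 3, 7, 8, 9, 10, 11; the zinc branch 4, 5, 6, 7–11 is equally long).

**Steps most likely to fail**

Step 7. Transmetalation at the aryl–palladium stage may outrun CO insertion and give direct aryl–benzyl coupling, or the zinc reagent may be consumed by homocoupling before the hindered acyl complex forms. The fallback builds the ketone by polar additions and sets out from 4. Lithiation as in step 3 gives 5, which is quenched with DMF to give 7-methoxy-5-(methoxymethoxy)-2,2-dimethyl-2H-chromene-6-carbaldehyde F1. MgCl2-promoted addition of the zinc reagent 10 in THF gives racemic 1-[7-methoxy-5-(methoxymethoxy)-2,2-dimethyl-2H-chromen-6-yl]-2-[4-(triisopropylsilyloxy)phenyl]ethanol F2. Oxidation with Dess–Martin periodinane (NaHCO3, CH2Cl2) returns to the route at 12.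

Step 10. The first [3,3] shift must join two fully substituted carbons, so the prenyl ether may fragment back to the phenol with loss of the C5 unit, or the sequence may stall before the Cope shift. The fallback replaces the sigmatropic transfer by cross-coupling and sets out from 13. NBS in CH2Cl2 at −20 °C should brominate the only free position of the activated ring, C8 (para to the C5 hydroxyl), giving 1-(8-bromo-5-hydroxy-7-methoxy-2,2-dimethyl-2H-chromen-6-yl)-2-[4-(triisopropylsilyloxy)phenyl]ethanone F3. Suzuki–Miyaura coupling with prenylboronic acid pinacol ester, using a palladium/biarylphosphine catalyst chosen for linear (α) selectivity and K3PO4 in THF/water, returns to the route at 18.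

Step 1. Annulation may also occur at the carbon between OH and OMe, and a second annulation may take place on the remaining hydroxyl, so site selectivity and mono-selectivity may be poor. The fallback fixes the site by metalation and sets out from 1. Double protection (MOMCl, i-Pr2NEt) gives 1-methoxy-3,5-bis(methoxymethoxy)benzene F4. n-BuLi in THF at 0 °C deprotonates the carbon between the two acetal oxygens to give [4-methoxy-2,6-bis(methoxymethoxy)phenyl]lithium F5. Addition to 2 gives 1-[4-methoxy-2,6-bis(methoxymethoxy)phenyl]-3-methylbut-2-en-1-ol F6. Methanolic HCl removes both acetals, and the o-hydroxybenzylic allylic alcohol cyclodehydrates through the o-quinone methide (oxa-6π closure), returning to the route at 3.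

**Further compounds**
F1 | step 7 | 7-methoxy-5-(methoxymethoxy)-2,2-dimethyl-2H-chromene-6-carbaldehyde | COc1cc2OC(C)(C)C=Cc2c(OCOC)c1C=O
F2 | step 7 | 1-[7-methoxy-5-(methoxymethoxy)-2,2-dimethyl-2H-chromen-6-yl]-2-[4-(triisopropylsilyloxy)phenyl]ethanol (racemic) | COc1cc2OC(C)(C)C=Cc2c(OCOC)c1C(O)Cc1ccc(O[Si](C(C)C)(C(C)C)C(C)C)cc1
F3 | step 10 | 1-(8-bromo-5-hydroxy-7-methoxy-2,2-dimethyl-2H-chromen-6-yl)-2-[4-(triisopropylsilyloxy)phenyl]ethanone | COc1c(Br)c2OC(C)(C)C=Cc2c(O)c1C(=O)Cc1ccc(O[Si](C(C)C)(C(C)C)C(C)C)cc1
F4 | step 1 | 1-methoxy-3,5-bis(methoxymethoxy)benzene | COCOc1cc(OC)cc(OCOC)c1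
F5 | step 1 | [4-methoxy-2,6-bis(methoxymethoxy)phenyl]lithium | COCOc1cc(OC)cc(OCOC)c1[Li]
F6 | step 1 | 1-[4-methoxy-2,6-bis(methoxymethoxy)phenyl]-3-methylbut-2-en-1-ol (racemic) | COCOc1cc(OC)cc(OCOC)c1C(O)C=C(C)C
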